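Assumption: positions follow eremophilane numbering (ring A = C1–C5 and C10, ring B = C5–C10); the SMILES is read as (3R,4R,5R) with a Z thioacrylate, and "α" means the face opposite the C5 methyl.

## Retrosynthetic overview

1. Target 20 ⇒ acyl C–O bond: diol 13 + (Z)-thioacrylic acid 19 (made from propargyl alcohol 14).
2. 13 ⇒ C11–O bond and C6=C7 alkene together, by a singlet-oxygen ene reaction on (+)-isopetasol 11.
3. 11 ⇒ C3–O bond and C4–H by a face-selective anti-Markovnikov hydration of the C3=C4 alkene of trienone 9 (new step; C5 controls C3 and C4).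
4. 9 ⇒ acetone aldol condensation on 6; 6 ⇒ Wittig methylenation and alkene isomerisation of (S)-Wieland–Miescher ketone 4.
5. 4 ⇒ dione 1 + enone 2: ring A is bought, ring B is closed in the proline annulation (sets C5); no further ring is formed.

## Route

Step 1
Reactants: 1 2-methylcyclohexane-1,3-dione; 2 methyl vinyl ketone
Product: 4 (S)-Wieland–Miescher ketone, via triketone 3 (not isolated)
Conditions: L-proline (35 mol%), DMSO, 35 °C, 90 h; one recrystallisation (Et2O–hexane, −20 °C) to ≥98% ee
Reagents that add atoms: none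
Why: Michael addition followed by proline-enamine intramolecular aldol condensation (Hajos–Parrish–Eder–Sauer–Wiechert Robinson annulation) closes ring B, and L-proline differentiates the two enantiotopic ring carbonyls so that the quaternary centre (later C5) is formed as S.

Step 2
Reactants: 4 (S)-Wieland–Miescher ketone
Product: 5 (R)-4a-methyl-5-methylidene-4,4a,5,6,7,8-hexahydronaphthalen-2(3H)-one
Conditions: Ph3PCH3Br (1.25 equiv), KOtBu (1.2 equiv), THF, 0 °C; then 4, 0 °C → rt, 2 h
Reagents that add atoms: methyltriphenylphosphonium bromide, C[P+](c1ccccc1)(c1ccccc1)c1ccccc1.[Br-]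
Why: Wittig methylenation is chemoselective for the saturated ketone because the conjugated carbonyl is less electrophilic and is masked as its dienolate by the basic ylide; the stereocentre is untouched (S becomes R only through CIP priorities).

Step 3
Reactants: 5 (R)-4a-methyl-5-methylidene-4,4a,5,6,7,8-hexahydronaphthalen-2(3H)-one
Product: 6 (R)-4a,5-dimethyl-4,4a,7,8-tetrahydronaphthalen-2(3H)-one
Conditions: p-TsOH·H2O (10 mol%), toluene, 80 °C
Reagents that add atoms: none
Why: acid-catalysed alkene isomerisation through the tertiary C4 cation gives the more stable trisubstituted C3=C4 alkene and stops there, since C5 is quaternary and further migration would need a secondary cation.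

Step 4
Reactants: 6 (R)-4a,5-dimethyl-4,4a,7,8-tetrahydronaphthalen-2(3H)-one
Product: 9 (R)-4a,5-dimethyl-3-(propan-2-ylidene)-4,4a,7,8-tetrahydronaphthalen-2(3H)-one, via aldol adduct 7 (not isolated), via tertiary mesylate 8 (not isolated)
Conditions: LDA (1.1 equiv), THF, −78 °C; acetone (1.5 equiv), −78 °C, 10 min; MsCl (1.6 equiv), −78 → 0 °C; DBU (3 equiv), 0 °C → rt
Reagents that add atoms: acetone, CC(C)=O
Why: kinetic α′-deprotonation of the enone at C7, aldol addition to acetone and base-induced elimination of the tertiary mesylate (aldol condensation) give the conjugated isopropylidene dienone; the transient C7 stereocentre is destroyed.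

Step 5
Reactants: 9 (R)-4a,5-dimethyl-3-(propan-2-ylidene)-4,4a,7,8-tetrahydronaphthalen-2(3H)-one
Product: 11 (+)-isopetasol, via isopetasol acetate 10 (not isolated)
Conditions: 9-mesityl-10-methylacridinium tetrafluoroborate (5 mol%), (PhS)2 (25 mol%), 2,6-lutidine (25 mol%), AcOH (5 equiv), 1,2-dichloroethane, 455 nm LEDs, N2, 23 °C; then evaporate, K2CO3, MeOH, rt
Reagents that add atoms: acetic acid, CC(=O)O
Why: Proposed new method: acridinium photoredox/thiol hydrogen-atom-transfer anti-Markovnikov hydroacyloxylation (closest known reaction type: alkene radical-cation hydrofunctionalisation of styrenes and simple acyclic or monocyclic alkenes) is extended to a ring-fused trisubstituted alkene beside a quaternary centre inside a cross-conjugated dienone and used as a formal syn hydration; the excited acridinium should oxidise only the electron-rich isolated C3=C4 bond, acetic acid adds reversibly at the less substituted C3 on the α face (the β face is 1,3-syn to the axial C5 methyl), PhSH formed in situ gives H to the tertiary C4 radical also from the α face (the β lobe is shielded by the adjacent C5 methyl), so the all-equatorial 3α-O/4β-CH3 isomer (3R,4R) is expected, and methanolysis of acetate 10 in the same flask frees the alcohol.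

Step 6
Reactants: 11 (+)-isopetasol
Product: 13 (4aR,5R,6R)-6-hydroxy-3-(2-hydroxypropan-2-yl)-4a,5-dimethyl-5,6,7,8-tetrahydronaphthalen-2(4aH)-one, via hydroperoxide 12 (not isolated)
Conditions: O2, 5,10,15,20-tetraphenylporphyrin (1 mol%), CH2Cl2, white LEDs, −20 °C; then PPh3 (1.2 equiv), −20 °C → rt
Reagents that add atoms: dioxygen, O=O
Why: Schenck ene reaction of singlet oxygen with the s-cis α-isopropylidene ketone puts oxygen on the β-carbon C11 and takes hydrogen from C6, the alkyl group geminal to the carbonyl (gem effect), so the C11–O bond and the C6=C7 alkene form together; PPh3 reduces the hydroperoxide, no stereocentre is created, and the electron-poor C9=C10 alkene and the C3 hydroxyl are inert.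

Step 7
Reactants: 14 propargyl alcohol
Product: 16 (Z)-3-iodo-2-methylprop-2-en-1-ol, via alkenylmagnesium 15 (not isolated)
Conditions: MeMgBr (2.5 equiv), CuI (10 mol%), THF, −10 °C → rt; then I2 (1.2 equiv), −10 °C; aq. NH4Cl/Na2S2O3 work-up
Reagents that add atoms: methylmagnesium bromide, C[Mg]Br; iodine, II
Why: copper-catalysed anti-carbomagnesiation of the propargylic alkoxide (Duboudin reaction) places magnesium cis to CH2O in a five-membered chelate, and iodinolysis with retention gives the Z vinyl iodide.

Step 8
Reactants: 16 (Z)-3-iodo-2-methylprop-2-en-1-ol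
Product: 18 (Z)-3-iodo-2-methylprop-2-enoic acid, via iodo enal 17 (not isolated)
Conditions: TEMPO (20 mol%), PhI(OAc)2 (2.2 equiv), MeCN/H2O 1:1, 0 °C → rt
Reagents that add atoms: water, O
Why: oxoammonium (TEMPO/PhI(OAc)2, Epp–Widlanski) oxidation takes the allylic alcohol to the aldehyde and its hydrate on to the acid without touching the vinyl iodide or its Z geometry.

Step 9
Reactants: 18 (Z)-3-iodo-2-methylprop-2-enoic acid
Product: 19 (Z)-2-methyl-3-(methylsulfanyl)prop-2-enoic acid
Conditions: NaSMe (2.5 equiv), CuI (10 mol%), 1,10-phenanthroline (20 mol%), DMF, 60 °C; then 1 M HCl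
Reagents that add atoms: sodium methanethiolate, C[S-].[Na+]
Why: copper-catalysed Ullmann-type C–S coupling of the vinyl iodide (equivalently an addition–elimination at the β-carbon) proceeds with retention and gives the Z thioacrylic acid.

Step 10
Reactants: 13 (4aR,5R,6R)-6-hydroxy-3-(2-hydroxypropan-2-yl)-4a,5-dimethyl-5,6,7,8-tetrahydronaphthalen-2(4aH)-one; 19 (Z)-2-methyl-3-(methylsulfanyl)prop-2-enoic acid
Product: 20 (1R,2R,8aR)-7-(2-hydroxypropan-2-yl)-1,8a-dimethyl-6-oxo-1,2,3,4,6,8a-hexahydronaphthalen-2-yl (2Z)-2-methyl-3-(methylsulfanyl)prop-2-enoate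
Conditions: DCC (1.3 equiv), DMAP (20 mol%), CH2Cl2, 0 °C → rt
Reagents that add atoms: none
Why: Steglich esterification acylates only the equatorial secondary C3 hydroxyl (the tertiary C11 hydroxyl is inert) and retains C3 because the C3–O bond is not broken.

## Compound list

1 | 2-methylcyclohexane-1,3-dione | CC1C(=O)CCCC1=O | starting material
2 | methyl vinyl ketone (but-3-en-2-one) | CC(=O)C=C | starting material
3 | 2-methyl-2-(3-oxobutyl)cyclohexane-1,3-dione | CC(=O)CCC1(C)C(=O)CCCC1=O | intermediate
4 | (S)-8a-methyl-3,4,8,8a-tetrahydronaphthalene-1,6(2H,7H)-dione ((S)-Wieland–Miescher ketone) | C[C@]12CCC(=O)C=C1CCCC2=O | intermediate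
5 | (R)-4a-methyl-5-methylidene-4,4a,5,6,7,8-hexahydronaphthalen-2(3H)-one | C[C@]12CCC(=O)C=C1CCCC2=C | intermediate
6 | (R)-4a,5-dimethyl-4,4a,7,8-tetrahydronaphthalen-2(3H)-one | C[C@]12CCC(=O)C=C1CCC=C2C | intermediate
7 | (4aR)-3-(2-hydroxypropan-2-yl)-4a,5-dimethyl-4,4a,7,8-tetrahydronaphthalen-2(3H)-one (both C3 epimers; lithium alkoxide in the flask) | C[C@]12CC(C(C)(C)O)C(=O)C=C1CCC=C2C | intermediate
8 | 2-[(4aR)-4a,5-dimethyl-2-oxo-2,3,4,4a,7,8-hexahydronaphthalen-3-yl]propan-2-yl methanesulfonate (both C3 epimers) | C[C@]12CC(C(C)(C)OS(C)(=O)=O)C(=O)C=C1CCC=C2C | intermediate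
9 | (R)-4a,5-dimethyl-3-(propan-2-ylidene)-4,4a,7,8-tetrahydronaphthalen-2(3H)-one (eremophila-3,7(11),9-trien-8-one) | C[C@]12CC(=C(C)C)C(=O)C=C1CCC=C2C | intermediate
10 | (1R,2R,8aR)-1,8a-dimethyl-6-oxo-7-(propan-2-ylidene)-1,2,3,4,6,7,8,8a-octahydronaphthalen-2-yl acetate (isopetasol acetate) | CC(=O)O[C@@H]1CCC2=CC(=O)C(=C(C)C)C[C@]2(C)[C@H]1C | intermediate
11 | (4aR,5R,6R)-6-hydroxy-4a,5-dimethyl-3-(propan-2-ylidene)-4,4a,5,6,7,8-hexahydronaphthalen-2(3H)-one ((+)-isopetasol; OH trans to C4 methyl, C4 methyl cis to C5 methyl) | O[C@@H]1CCC2=CC(=O)C(=C(C)C)C[C@]2(C)[C@H]1C | intermediate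
12 | (4aR,5R,6R)-3-(2-hydroperoxypropan-2-yl)-6-hydroxy-4a,5-dimethyl-5,6,7,8-tetrahydronaphthalen-2(4aH)-one | O[C@@H]1CCC2=CC(=O)C(C(C)(C)OO)=C[C@]2(C)[C@H]1C | intermediate
13 | (4aR,5R,6R)-6-hydroxy-3-(2-hydroxypropan-2-yl)-4a,5-dimethyl-5,6,7,8-tetrahydronaphthalen-2(4aH)-one | O[C@@H]1CCC2=CC(=O)C(C(C)(C)O)=C[C@]2(C)[C@H]1C | intermediate
14 | propargyl alcohol (prop-2-yn-1-ol) | C#CCO | starting material
15 | (Z)-3-(bromomagnesio)-2-methylprop-2-en-1-olate bromomagnesium salt (Mg cis to CH2O) | Br[Mg]/C=C(/C)CO[Mg]Br | intermediate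
16 | (Z)-3-iodo-2-methylprop-2-en-1-ol | I/C=C(/C)CO | intermediate
17 | (Z)-3-iodo-2-methylprop-2-enal | I/C=C(/C)C=O | intermediate
18 | (Z)-3-iodo-2-methylprop-2-enoic acid | I/C=C(/C)C(=O)O | intermediate
19 | (Z)-2-methyl-3-(methylsulfanyl)prop-2-enoic acid | CS/C=C(/C)C(=O)O | intermediate
20 | (1R,2R,8aR)-7-(2-hydroxypropan-2-yl)-1,8a-dimethyl-6-oxo-1,2,3,4,6,8a-hexahydronaphthalen-2-yl (2Z)-2-methyl-3-(methylsulfanyl)prop-2-enoate (CNP0150028.1) | CS/C=C(/C)C(=O)O[C@@H]1CCC2=CC(=O)C(C(C)(C)O)=C[C@]2(C)[C@H]1C | target

## Step count and risks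

Total step count: 10. Longest linear sequence: 7 (steps 1–6 and 10); steps 7–9 make the side-chain acid.

Stereocentres: C5 is set in step 1, C3 and C4 in step 5, and the Z alkene in step 7; none of them is α to a carbonyl or otherwise epimerisable in later steps.

Three steps most likely to fail:

Step 5 (the proposed new step). Possible failures are competing oxidation of the dienone, poor face selectivity at C3 or C4, and a 1,2-vinyl shift of the homoallylic C4 radical if hydrogen transfer is slow; the high disulfide loading is meant to outrun the last. The fallback sets out from 9 and uses known chemistry. mCPBA with NaHCO3 in CH2Cl2 at 0 °C epoxidises only the isolated electron-rich C3=C4 alkene, from the face opposite the C5 methyl, to give 3α,4α-epoxyeremophila-7(11),9-dien-8-one F1. Titanocene monochloride Cp2TiCl (from Cp2TiCl2 and Mn dust, THF) with 1,4-cyclohexadiene then opens the epoxide homolytically to the tertiary C4 radical with oxygen kept on C3 (Nugent–RajanBabu reductive opening). Hydrogen is delivered from the open α face, and the sequence comes back to the route at 11.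

Step 6. The ene reaction may be slow for the electron-poor alkene or may give some of the regioisomer with oxygen on C7 and an isopropenyl group. The fallback sets out from 11: NBS in THF–water adds bromine to the α-carbon C7 and water to the tertiary β-carbon C11, giving the 7-bromo-11-hydroxy bromohydrin F2. Li2CO3/LiBr in DMF at 100 °C then eliminates HBr toward C6, the only position with β-hydrogens, and the sequence comes back to the route at 13.

Step 10. The push–pull thioacrylic acid is a sluggish acyl donor and DMAP can isomerise Z to E by conjugate addition. The fallback sets out from 13: DCC/DMAP coupling with the geometrically robust iodo acid 18 gives the (Z)-3-iodo-2-methylacrylate ester F3. NaSMe (1.05 equiv, THF, −20 °C) then replaces iodide by addition–elimination with retention (nucleophilic vinylic substitution), and the sequence arrives at 20.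

Further compounds
F1 | step 5 | 3α,4α-epoxyeremophila-7(11),9-dien-8-one (oxirane trans to the C5 methyl; 3R,4S,5S) | C[C@]12CC(=C(C)C)C(=O)C=C1CC[C@H]3O[C@@]23C
F2 | step 6 | (4aR,5R,6R)-3-bromo-6-hydroxy-3-(2-hydroxypropan-2-yl)-4a,5-dimethyl-4,4a,5,6,7,8-hexahydronaphthalen-2(3H)-one (both C3 epimers) | O[C@@H]1CCC2=CC(=O)C(Br)(C(C)(C)O)C[C@]2(C)[C@H]1C
F3 | step 10 | (1R,2R,8aR)-7-(2-hydroxypropan-2-yl)-1,8a-dimethyl-6-oxo-1,2,3,4,6,8a-hexahydronaphthalen-2-yl (2Z)-3-iodo-2-methylprop-2-enoate | I/C=C(/C)C(=O)O[C@@H]1CCC2=CC(=O)C(C(C)(C)O)=C[C@]2(C)[C@H]1C
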